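The plan rests on cutting the cyclopropane (ring atoms C5, C6, C7; chain numbered from the ester carbonyl C1) at C5–C6 and C5–C7. The feature used is that C6 is an unsubstituted ring CH2 while C7 adjoins the methyl-bearing C8, which is the imprint of a terminal epoxide (C6–C7) hung on a 2-methyl-1,3-dioxygenated C7–C9 unit available in enantiopure form. In a single operation a phosphonoacetate anion opens the epoxide at C6, phosphorus shifts to the C7 oxygen and the ester enolate closes the ring with inversion at C7, giving the trans ring and fixing C5 and C7 next to C8. The precursor is a trityl-protected (2S)-oxirane carrying the (R)-configured side chain.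

Key step: step 6

Remarks on the chemistry (assumptions)
- Numbering: C1 ester carbonyl, C5–C6–C7 cyclopropane, C8 and C16 the CH(CH3) centres, C9=C10–C11=C12 the diene, C18≡C19–Br the bromoalkyne. In this numbering the target is 5R,7R,8R,16S with 9E,11E.
- The C9 oxygen is carried as a trityl (triphenylmethyl) ether. A silyl group would sit 1,3 to the C7 alkoxide formed in the key step and could transfer to it under hot base. Trityl cannot migrate, is inert to NaH, LiAlH4, Grignard reagents and ozone, and leaves under mild acid.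
- The hydrolytic kinetic resolution is assumed to follow its usual sense for alkyl-substituted terminal epoxides (the (S,S)-catalyst leaves the (S)-oxirane) despite the neighbouring C8 centre. Salen = N,N′-bis(3,5-di-tert-butylsalicylidene)cyclohexane-1,2-diamine dianion.

Step 1
Reactants: 1 methyl (2R)-3-hydroxy-2-methylpropanoate
Product: 2 methyl (2R)-2-methyl-3-(trityloxy)propanoate
Conditions: TrCl, Et3N, DMAP (cat.), CH2Cl2, 0 °C → rt
Reagents that add atoms: trityl chloride, ClC(c1ccccc1)(c1ccccc1)c1ccccc1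
Why: O-tritylation of the primary alcohol (SN1-type etherification) under amine base should proceed without touching the C8 centre, which carries no acidic activation beyond the ester.

Step 2
Reactants: 2 methyl (2R)-2-methyl-3-(trityloxy)propanoate
Product: 3 (2R)-2-methyl-3-(trityloxy)propanal
Conditions: i-Bu2AlH (1.1 equiv), CH2Cl2, −78 °C; MeOH, then aq. potassium sodium tartrate
Reagents that add atoms: none
Why: Partial hydride reduction of the ester should stop at the aldehyde because the tetrahedral aluminium hemiacetal is stable at −78 °C and collapses only on work-up.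

Step 3
Reactants: 3 (2R)-2-methyl-3-(trityloxy)propanal
Product: 4 trityl [(2S)-2-methylbut-3-en-1-yl] ether
Conditions: Ph3PCH3Br, NaN(SiMe3)2, THF, 0 °C; then 3, −78 → 0 °C
Reagents that add atoms: methyltriphenylphosphonium bromide, C[P+](c1ccccc1)(c1ccccc1)c1ccccc1.[Br-]
Why: Wittig methylenation with the salt-free, non-stabilised ylide at low temperature should install C6 without epimerising the α-centre C8 (the descriptor changes only through priority).

Step 4
Reactants: 4 trityl [(2S)-2-methylbut-3-en-1-yl] ether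
Product: 5 2-[(2R)-1-(trityloxy)propan-2-yl]oxirane (both oxirane epimers)
Conditions: mCPBA, NaHCO3, CH2Cl2, 0 °C → rt
Reagents that add atoms: 3-chloroperbenzoic acid, OOC(=O)c1cccc(Cl)c1
Why: Prilezhaev epoxidation of the monosubstituted alkene is reliable under bicarbonate buffer, and since C8 is expected to exert little facial control, the C7 configuration is deliberately left to step 5.

Step 5
Reactants: 5 2-[(2R)-1-(trityloxy)propan-2-yl]oxirane (both oxirane epimers)
Product: 6 (2S)-2-[(2R)-1-(trityloxy)propan-2-yl]oxirane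
Conditions: (S,S)-(salen)Co(OAc) (2 mol%), H2O (1.1 equiv relative to the (2R)-oxirane epimer), THF (minimal), 0 °C → rt
Reagents that add atoms: none
Why: Hydrolytic kinetic resolution, in which the chiral trivalent-cobalt salen complex should hydrolyse only the (2R)-oxirane epimer to its diol, so that C7 of the surviving epoxide is set by the catalyst while C8 is untouched.

Step 6
Reactants: 6 (2S)-2-[(2R)-1-(trityloxy)propan-2-yl]oxirane; 7 triethyl phosphonoacetate
Product: 10 ethyl (1R,2S)-2-[(2S)-1-(trityloxy)propan-2-yl]cyclopropane-1-carboxylate, via hydroxy phosphonate adduct 8 (not isolated), via phosphate ester enolate 9 (not isolated)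
Conditions: NaH (2.4 equiv), 7 (2.5 equiv), DME, 0 °C → rt; then 6, 130 °C (sealed vessel), 18 h
Reagents that add atoms: none
Why: The sodium salt of 7 attacks the unsubstituted oxirane carbon C6 in an SN2 opening to give alkoxide 8, whose C7 oxygen adds to phosphorus to form a five-membered oxaphospholane that collapses by P–C5 cleavage to the phosphate-bearing ester enolate 9, which then displaces the phosphate at C7. The closest known reaction type is the Wadsworth–Emmons cyclopropanation of enantiopure terminal epoxides with phosphonoacetate anions, applied here to an α-branched epoxide that calls for the higher temperature. The cyclopropane is closed by a 3-exo-tet C-alkylation (C5–C7) after the intermolecular C5–C6 bond formation. C7 is set by inversion in the intramolecular backside displacement, so the (2S)-oxirane gives the ring configuration of the target; C5 is set trans to the C7 side chain because closure places the ester anti to that substituent, with base-mediated equilibration at the ester-bearing carbon as a backstop; C8 is carried through unchanged. The step needs opening at C6 rather than C7 and phosphoryl transfer rather than lactonisation onto the ester, which the hindered α-branched C7, the excess of phosphonate anion and a trityl ether that cannot migrate to the C7 alkoxide should secure.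

Step 7
Reactants: 10 ethyl (1R,2S)-2-[(2S)-1-(trityloxy)propan-2-yl]cyclopropane-1-carboxylate
Product: 11 [(1R,2S)-2-[(2S)-1-(trityloxy)propan-2-yl]cyclopropyl]methanol
Conditions: LiAlH4, THF, 0 °C; Fieser work-up
Reagents that add atoms: none
Why: Hydride reduction of the ester to the primary alcohol (C4) leaves the cyclopropane and the trityl ether untouched.

Step 8
Reactants: 11 [(1R,2S)-2-[(2S)-1-(trityloxy)propan-2-yl]cyclopropyl]methanol
Product: 12 [(1R,2S)-2-[(2S)-1-(trityloxy)propan-2-yl]cyclopropyl]methyl 4-methylbenzenesulfonate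
Conditions: TsCl, Et3N, DMAP (cat.), CH2Cl2, 0 °C; used cold and without chromatography
Reagents that add atoms: 4-toluenesulfonyl chloride, Cc1ccc(cc1)S(Cl)(=O)=O
Why: O-sulfonylation of the primary alcohol is routine, and keeping the cyclopropylcarbinyl tosylate cold and basic should suppress its ionisation before the coupling.

Step 9
Reactants: 12 [(1R,2S)-2-[(2S)-1-(trityloxy)propan-2-yl]cyclopropyl]methyl 4-methylbenzenesulfonate; 13 but-3-en-1-ylmagnesium bromide
Product: 14 trityl [(2S)-2-[(1R,2R)-2-(pent-4-en-1-yl)cyclopropyl]propyl] ether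
Conditions: 13 (3 equiv), Li2CuCl4 (5 mol%), THF, −78 → 0 °C
Reagents that add atoms: none
Why: Copper-catalysed cross-coupling of a Grignard reagent with a primary tosylate (Kochi type) forms C4–C3 by an SN2-like displacement at copper, a pathway that should leave the cyclopropylcarbinyl unit closed because no free radical or cation is involved.

Step 10
Reactants: 14 trityl [(2S)-2-[(1R,2R)-2-(pent-4-en-1-yl)cyclopropyl]propyl] ether
Product: 16 methyl 4-[(1R,2R)-2-[(2S)-1-(trityloxy)propan-2-yl]cyclopropyl]butanoate, via butanal intermediate 15 (not isolated)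
Conditions: O3, NaOH (2.5 M in MeOH), CH2Cl2, −78 °C; then H2O/Et2O, warm to rt
Reagents that add atoms: ozone, [O-][O+]=O; methanol, CO
Why: Ozonolysis in methanolic NaOH cleaves the terminal alkene to aldehyde 15, whose methyl hemiacetal alkoxide is oxidised by further ozone straight to the methyl ester (C1), while the cyclopropane and the unactivated trityl arenes are inert at −78 °C.

Step 11
Reactants: 16 methyl 4-[(1R,2R)-2-[(2S)-1-(trityloxy)propan-2-yl]cyclopropyl]butanoate
Product: 17 methyl 4-[(1R,2R)-2-[(2S)-1-hydroxypropan-2-yl]cyclopropyl]butanoate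
Conditions: TsOH·H2O (cat.), MeOH/CH2Cl2, rt
Reagents that add atoms: none
Why: Acid-catalysed detritylation (SN1 loss of the trityl cation, trapped by methanol) frees the C9 alcohol, and methanol as solvent makes any ester exchange degenerate.

Step 12
Reactants: 17 methyl 4-[(1R,2R)-2-[(2S)-1-hydroxypropan-2-yl]cyclopropyl]butanoate
Product: 18 methyl 4-[(1R,2R)-2-[(2S)-1-oxopropan-2-yl]cyclopropyl]butanoate
Conditions: Dess–Martin periodinane, NaHCO3, CH2Cl2, 0 °C → rt; used directly
Reagents that add atoms: none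
Why: Dess–Martin oxidation under buffered, non-basic conditions should give the C9 aldehyde without epimerising the adjacent C8 centre.

Step 13
Reactants: 18 methyl 4-[(1R,2R)-2-[(2S)-1-oxopropan-2-yl]cyclopropyl]butanoate
Product: 19 methyl 4-[(1R,2R)-2-[(2R,3E)-4-(4,4,5,5-tetramethyl-1,3,2-dioxaborolan-2-yl)but-3-en-2-yl]cyclopropyl]butanoate
Conditions: Cl2CHBpin, CrCl2, LiI, THF, rt
Reagents that add atoms: 2-(dichloromethyl)-4,4,5,5-tetramethyl-1,3,2-dioxaborolane, ClC(Cl)B1OC(C)(C)C(C)(C)O1
Why: Takai–Utimoto borylolefination, in which a geminal dichromium reagent adds to the aldehyde and eliminates anti to give the E-alkenylboronate (C9=C10) under non-basic conditions that tolerate the ester and the α-centre.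

Step 14
Reactants: 20 (3S)-3,7-dimethyloct-6-enal ((S)-citronellal)
Product: 21 (4S)-4,8-dimethylnon-7-en-1-yne
Conditions: dimethyl (1-diazo-2-oxopropyl)phosphonate, K2CO3, MeOH, 0 °C → rt
Reagents that add atoms: dimethyl (1-diazo-2-oxopropyl)phosphonate, COP(=O)(OC)C(=[N+]=[N-])C(C)=O
Why: Ohira–Bestmann (Seyferth–Gilbert) homologation converts the aldehyde C18 into the C18≡C19 alkyne, and the C16 centre is β to the carbonyl and not at risk.

Step 15
Reactants: 21 (4S)-4,8-dimethylnon-7-en-1-yne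
Product: 23 [(4S)-4,8-dimethylnon-7-en-1-yn-1-yl]tri(propan-2-yl)silane, via lithium acetylide 22 (not isolated)
Conditions: n-BuLi, THF, −78 °C; then i-Pr3SiOTf, −78 °C → rt
Reagents that add atoms: triisopropylsilyl trifluoromethanesulfonate, CC(C)[Si](C(C)C)(C(C)C)OS(=O)(=O)C(F)(F)F
Why: Deprotonation and C-silylation of the terminal alkyne gives a bulky silylalkyne that should stay inert to ozone, acetylide, carboalumination and palladium in the following steps.

Step 16
Reactants: 23 [(4S)-4,8-dimethylnon-7-en-1-yn-1-yl]tri(propan-2-yl)silane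
Product: 25 (4S)-4-methyl-7-[tri(propan-2-yl)silyl]hept-6-yn-1-ol, via ozonolysis aldehyde 24 (not isolated)
Conditions: O3, CH2Cl2/MeOH, −78 °C (Sudan red 7B end point); then NaBH4, −78 °C → rt
Reagents that add atoms: ozone, [O-][O+]=O
Why: Chemoselective ozonolysis of the electron-rich trisubstituted alkene with reductive work-up gives the C13 alcohol, the silylalkyne reacting far more slowly with ozone.

Step 17
Reactants: 25 (4S)-4-methyl-7-[tri(propan-2-yl)silyl]hept-6-yn-1-ol
Product: 26 [(4S)-7-iodo-4-methylhept-1-yn-1-yl]tri(propan-2-yl)silane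
Conditions: I2, PPh3, imidazole, CH2Cl2, 0 °C → rt
Reagents that add atoms: iodine, II
Why: Appel-type iodination converts the primary alcohol into the iodide by SN2 displacement of the oxyphosphonium group.

Step 18
Reactants: 26 [(4S)-7-iodo-4-methylhept-1-yn-1-yl]tri(propan-2-yl)silane
Product: 27 [(4S)-4-methylnona-1,8-diyn-1-yl]tri(propan-2-yl)silane
Conditions: LiC≡CH·H2NCH2CH2NH2, DMSO, 10 °C → rt
Reagents that add atoms: lithium acetylide–ethylenediamine complex, [Li+].[C-]#C.NCCN
Why: SN2 alkylation of lithium acetylide by the unhindered primary iodide in DMSO adds C12 and C11 as a terminal alkyne, the triisopropylsilyl alkyne being stable to the reagent.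

Step 19
Reactants: 27 [(4S)-4-methylnona-1,8-diyn-1-yl]tri(propan-2-yl)silane
Product: 29 [(4S,8E)-9-iodo-4,8-dimethylnon-8-en-1-yn-1-yl]tri(propan-2-yl)silane, via alkenyl dimethylalane 28 (not isolated)
Conditions: AlMe3, Cp2ZrCl2, CH2Cl2, 0 °C → rt; then I2, THF, −30 → 0 °C
Reagents that add atoms: trimethylaluminium, C[Al](C)C; iodine, II
Why: Zirconium-catalysed carboalumination (Negishi) adds methyl and aluminium syn across the terminal alkyne with aluminium at C11, and iodinolysis with retention gives the E-configured C11=C12 iodoalkene, the hindered silylalkyne not taking part.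

Step 20
Reactants: 19 methyl 4-[(1R,2R)-2-[(2R,3E)-4-(4,4,5,5-tetramethyl-1,3,2-dioxaborolan-2-yl)but-3-en-2-yl]cyclopropyl]butanoate; 29 [(4S,8E)-9-iodo-4,8-dimethylnon-8-en-1-yn-1-yl]tri(propan-2-yl)silane
Product: 30 methyl 4-[(1R,2R)-2-[(2R,3E,5E,10S)-6,10-dimethyl-13-[tri(propan-2-yl)silyl]trideca-3,5-dien-12-yn-2-yl]cyclopropyl]butanoate
Conditions: PdCl2(dppf) (5 mol%), K3PO4 (aq.), THF, degassed, rt → 40 °C
Reagents that add atoms: none
Why: Suzuki–Miyaura coupling of the alkenyl iodide with the alkenylboronate forms C10–C11 with retention of both alkene geometries, and the mild phosphate base spares the methyl ester.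

Step 21
Reactants: 30 methyl 4-[(1R,2R)-2-[(2R,3E,5E,10S)-6,10-dimethyl-13-[tri(propan-2-yl)silyl]trideca-3,5-dien-12-yn-2-yl]cyclopropyl]butanoate
Product: 31 methyl 4-[(1R,2R)-2-[(2R,3E,5E,10S)-6,10-dimethyltrideca-3,5-dien-12-yn-2-yl]cyclopropyl]butanoate
Conditions: Bu4NF, THF, 0 °C → rt
Reagents that add atoms: none
Why: Fluoride-induced protodesilylation of the alkynylsilane is fast at 0 °C and should leave the ester and the diene unchanged.

Step 22
Reactants: 31 methyl 4-[(1R,2R)-2-[(2R,3E,5E,10S)-6,10-dimethyltrideca-3,5-dien-12-yn-2-yl]cyclopropyl]butanoate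
Product: 32 methyl 4-[(1R,2R)-2-[(2R,3E,5E,10S)-13-bromo-6,10-dimethyltrideca-3,5-dien-12-yn-2-yl]cyclopropyl]butanoate
Conditions: NBS (1.05 equiv), AgNO3 (10 mol%), acetone, 0 °C, dark
Reagents that add atoms: N-bromosuccinimide, BrN1C(=O)CCC1=O
Why: Silver-catalysed electrophilic bromination of the terminal alkyne proceeds through a silver acetylide that should capture NBS much faster than the diene does under short, cold, light-free exposure.

Compound list
1 | methyl (2R)-3-hydroxy-2-methylpropanoate | COC(=O)[C@H](C)CO | starting material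
2 | methyl (2R)-2-methyl-3-(trityloxy)propanoate | COC(=O)[C@H](C)COC(c1ccccc1)(c1ccccc1)c1ccccc1 | intermediate
3 | (2R)-2-methyl-3-(trityloxy)propanal | O=C[C@H](C)COC(c1ccccc1)(c1ccccc1)c1ccccc1 | intermediate
4 | trityl [(2S)-2-methylbut-3-en-1-yl] ether | C=C[C@H](C)COC(c1ccccc1)(c1ccccc1)c1ccccc1 | intermediate
5 | 2-[(2R)-1-(trityloxy)propan-2-yl]oxirane (both oxirane epimers) | C1OC1[C@H](C)COC(c2ccccc2)(c2ccccc2)c2ccccc2 | intermediate
6 | (2S)-2-[(2R)-1-(trityloxy)propan-2-yl]oxirane | C1O[C@H]1[C@H](C)COC(c2ccccc2)(c2ccccc2)c2ccccc2 | intermediate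
7 | triethyl phosphonoacetate | CCOC(=O)CP(=O)(OCC)OCC | starting material
8 | ethyl (4R,5R)-2-(diethoxyphosphoryl)-4-hydroxy-5-methyl-6-(trityloxy)hexanoate (sodium salt in the flask, C2 unassigned) | CCOC(=O)C(P(=O)(OCC)OCC)C[C@@H](O)[C@H](C)COC(c1ccccc1)(c1ccccc1)c1ccccc1 | intermediate
9 | ethyl (4R,5R)-4-[(diethoxyphosphoryl)oxy]-5-methyl-6-(trityloxy)hexanoate (as its sodium enolate in the flask) | CCOC(=O)CC[C@@H](OP(=O)(OCC)OCC)[C@H](C)COC(c1ccccc1)(c1ccccc1)c1ccccc1 | intermediate
10 | ethyl (1R,2S)-2-[(2S)-1-(trityloxy)propan-2-yl]cyclopropane-1-carboxylate | CCOC(=O)[C@@H]1C[C@H]1[C@H](C)COC(c2ccccc2)(c2ccccc2)c2ccccc2 | intermediate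
11 | [(1R,2S)-2-[(2S)-1-(trityloxy)propan-2-yl]cyclopropyl]methanol | OC[C@@H]1C[C@H]1[C@H](C)COC(c2ccccc2)(c2ccccc2)c2ccccc2 | intermediate
12 | [(1R,2S)-2-[(2S)-1-(trityloxy)propan-2-yl]cyclopropyl]methyl 4-methylbenzenesulfonate | Cc1ccc(cc1)S(=O)(=O)OC[C@@H]1C[C@H]1[C@H](C)COC(c2ccccc2)(c2ccccc2)c2ccccc2 | intermediate
13 | but-3-en-1-ylmagnesium bromide (THF solution) | C=CCC[Mg]Br | starting material
14 | trityl [(2S)-2-[(1R,2R)-2-(pent-4-en-1-yl)cyclopropyl]propyl] ether | C=CCCC[C@@H]1C[C@H]1[C@H](C)COC(c2ccccc2)(c2ccccc2)c2ccccc2 | intermediate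
15 | 4-[(1R,2R)-2-[(2S)-1-(trityloxy)propan-2-yl]cyclopropyl]butanal (as methyl hemiacetal alkoxide in the flask) | O=CCCC[C@@H]1C[C@H]1[C@H](C)COC(c2ccccc2)(c2ccccc2)c2ccccc2 | intermediate
16 | methyl 4-[(1R,2R)-2-[(2S)-1-(trityloxy)propan-2-yl]cyclopropyl]butanoate | COC(=O)CCC[C@@H]1C[C@H]1[C@H](C)COC(c2ccccc2)(c2ccccc2)c2ccccc2 | intermediate
17 | methyl 4-[(1R,2R)-2-[(2S)-1-hydroxypropan-2-yl]cyclopropyl]butanoate | COC(=O)CCC[C@@H]1C[C@H]1[C@H](C)CO | intermediate
18 | methyl 4-[(1R,2R)-2-[(2S)-1-oxopropan-2-yl]cyclopropyl]butanoate | COC(=O)CCC[C@@H]1C[C@H]1[C@H](C)C=O | intermediate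
19 | methyl 4-[(1R,2R)-2-[(2R,3E)-4-(4,4,5,5-tetramethyl-1,3,2-dioxaborolan-2-yl)but-3-en-2-yl]cyclopropyl]butanoate | COC(=O)CCC[C@@H]1C[C@H]1[C@H](C)/C=C/B2OC(C)(C)C(C)(C)O2 | intermediate
20 | (3S)-3,7-dimethyloct-6-enal ((S)-citronellal) | CC(C)=CCC[C@H](C)CC=O | starting material
21 | (4S)-4,8-dimethylnon-7-en-1-yne | CC(C)=CCC[C@H](C)CC#C | intermediate
22 | lithium (4S)-4,8-dimethylnon-7-en-1-yn-1-ide | CC(C)=CCC[C@H](C)CC#C[Li] | intermediate
23 | [(4S)-4,8-dimethylnon-7-en-1-yn-1-yl]tri(propan-2-yl)silane | CC(C)=CCC[C@H](C)CC#C[Si](C(C)C)(C(C)C)C(C)C | intermediate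
24 | (4S)-4-methyl-7-[tri(propan-2-yl)silyl]hept-6-ynal | O=CCC[C@H](C)CC#C[Si](C(C)C)(C(C)C)C(C)C | intermediate
25 | (4S)-4-methyl-7-[tri(propan-2-yl)silyl]hept-6-yn-1-ol | OCCC[C@H](C)CC#C[Si](C(C)C)(C(C)C)C(C)C | intermediate
26 | [(4S)-7-iodo-4-methylhept-1-yn-1-yl]tri(propan-2-yl)silane | ICCC[C@H](C)CC#C[Si](C(C)C)(C(C)C)C(C)C | intermediate
27 | [(4S)-4-methylnona-1,8-diyn-1-yl]tri(propan-2-yl)silane | C#CCCC[C@H](C)CC#C[Si](C(C)C)(C(C)C)C(C)C | intermediate
28 | [(1E,6S)-2,6-dimethyl-9-[tri(propan-2-yl)silyl]non-1-en-8-yn-1-yl]dimethylalumane | C[Al](C)/C=C(\C)CCC[C@H](C)CC#C[Si](C(C)C)(C(C)C)C(C)C | intermediate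
29 | [(4S,8E)-9-iodo-4,8-dimethylnon-8-en-1-yn-1-yl]tri(propan-2-yl)silane | I/C=C(\C)CCC[C@H](C)CC#C[Si](C(C)C)(C(C)C)C(C)C | intermediate
30 | methyl 4-[(1R,2R)-2-[(2R,3E,5E,10S)-6,10-dimethyl-13-[tri(propan-2-yl)silyl]trideca-3,5-dien-12-yn-2-yl]cyclopropyl]butanoate | COC(=O)CCC[C@@H]1C[C@H]1[C@H](C)/C=C/C=C(\C)CCC[C@H](C)CC#C[Si](C(C)C)(C(C)C)C(C)C | intermediate
31 | methyl 4-[(1R,2R)-2-[(2R,3E,5E,10S)-6,10-dimethyltrideca-3,5-dien-12-yn-2-yl]cyclopropyl]butanoate | COC(=O)CCC[C@@H]1C[C@H]1[C@H](C)/C=C/C=C(\C)CCC[C@H](C)CC#C | intermediate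
32 | methyl 4-[(1R,2R)-2-[(2R,3E,5E,10S)-13-bromo-6,10-dimethyltrideca-3,5-dien-12-yn-2-yl]cyclopropyl]butanoate | COC(=O)CCC[C@@H]1C[C@H]1[C@H](C)/C=C/C=C(\C)CCC[C@H](C)CC#CBr | target

Total step count: 22.
Longest linear sequence: 16 steps (steps 1–13, then 20–22); the six steps 14–19 prepare the C11–C19 partner.

Steps most likely to fail

Step 6. The phosphoryl transfer and ring closure at the hindered, α-branched C7 may be slow, so that the opened adduct stalls or lactonises onto its ester instead of closing the ring. The fallback sets out from 3 and returns at 11, building the ring by a directed carbenoid addition instead. Wittig olefination of 3 with Ph3P=CHCO2Et (CH2Cl2, rt) should give ethyl (2E,4S)-4-methyl-5-(trityloxy)pent-2-enoate F1. Reduction with i-Bu2AlH (CH2Cl2, −78 °C) should give (2E,4S)-4-methyl-5-(trityloxy)pent-2-en-1-ol F2. Simmons–Smith cyclopropanation of F2 with Zn(CH2I)2 (from Et2Zn and CH2I2) in the presence of the (4S,5S)-2-butyl-N,N,N′,N′-tetramethyl-1,3,2-dioxaborolane-4,5-dicarboxamide ligand (CH2Cl2, 0 °C → rt) should then give 11. The E-alkene fixes the trans ring and the ligand the absolute sense at C5 and C7.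

Step 9. The cyclopropylcarbinyl tosylate may ionise or open by single-electron transfer (homoallyl or cyclobutyl skeletons), or undergo halide exchange without C–C bond formation. The fallback sets out from 11 and returns at 16, avoiding any leaving group on C4. Dess–Martin oxidation should give (1R,2S)-2-[(2S)-1-(trityloxy)propan-2-yl]cyclopropane-1-carbaldehyde F3. Wittig reaction with the ylide from (2-carboxyethyl)triphenylphosphonium bromide and NaN(SiMe3)2 (2 equiv, THF, −78 °C → rt) should give (3Z)-4-[(1S,2R)-2-[(2S)-1-(trityloxy)propan-2-yl]cyclopropyl]but-3-enoic acid F4. Diimide reduction (TsNHNH2, NaOAc, DME/H2O, reflux), which saturates the alkene without opening the vinylcyclopropane, should give 4-[(1R,2R)-2-[(2S)-1-(trityloxy)propan-2-yl]cyclopropyl]butanoic acid F5. Esterification with Me3SiCHN2 (MeOH/toluene) gives 16.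

Step 22. Electrophilic bromine may add to, or substitute on, the electron-rich C9–C12 diene in competition with bromination of the silver acetylide. The fallback sets out from 20 and returns at 32, making the bromoalkyne by elimination so that no electrophilic bromine meets the diene.
- Reduction of 20 (NaBH4, MeOH) should give (3S)-3,7-dimethyloct-6-en-1-ol F6, and silylation (t-BuMe2SiCl, imidazole) tert-butyl{[(3S)-3,7-dimethyloct-6-en-1-yl]oxy}dimethylsilane F7.
- Ozonolysis with NaBH4 work-up should give (4S)-6-[(tert-butyldimethylsilyl)oxy]-4-methylhexan-1-ol F8, and iodination (I2, PPh3, imidazole) tert-butyl{[(3S)-6-iodo-3-methylhexyl]oxy}dimethylsilane F9.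
- Alkylation of LiC≡CH·H2NCH2CH2NH2 (DMSO) should give tert-butyldimethyl{[(3S)-3-methyloct-7-yn-1-yl]oxy}silane F10, and carboalumination–iodination (AlMe3, Cp2ZrCl2; I2) tert-butyl{[(3S,7E)-8-iodo-3,7-dimethyloct-7-en-1-yl]oxy}dimethylsilane F11.
- Suzuki–Miyaura coupling of F11 with 19 (PdCl2(dppf), K3PO4) should give methyl 4-[(1R,2R)-2-[(2R,3E,5E,10S)-12-[(tert-butyldimethylsilyl)oxy]-6,10-dimethyldodeca-3,5-dien-2-yl]cyclopropyl]butanoate F12.
- HF·pyridine (THF) should free methyl 4-[(1R,2R)-2-[(2R,3E,5E,10S)-12-hydroxy-6,10-dimethyldodeca-3,5-dien-2-yl]cyclopropyl]butanoate F13, and Dess–Martin oxidation should give methyl 4-[(1R,2R)-2-[(2R,3E,5E,10S)-6,10-dimethyl-12-oxododeca-3,5-dien-2-yl]cyclopropyl]butanoate F14.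
- Ramirez dibromoolefination (CBr4, PPh3, CH2Cl2, 0 °C) should give methyl 4-[(1R,2R)-2-[(2R,3E,5E,10S)-13,13-dibromo-6,10-dimethyltrideca-3,5,12-trien-2-yl]cyclopropyl]butanoate F15.
- E2 loss of HBr with NaN(SiMe3)2 (THF, −78 °C, cold acidic quench so that any ester enolate is simply reprotonated) should deliver 32.

Further compounds
F1 | step 6 | ethyl (2E,4S)-4-methyl-5-(trityloxy)pent-2-enoate | CCOC(=O)/C=C/[C@H](C)COC(c1ccccc1)(c1ccccc1)c1ccccc1
F2 | step 6 | (2E,4S)-4-methyl-5-(trityloxy)pent-2-en-1-ol | OC/C=C/[C@H](C)COC(c1ccccc1)(c1ccccc1)c1ccccc1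
F3 | step 9 | (1R,2S)-2-[(2S)-1-(trityloxy)propan-2-yl]cyclopropane-1-carbaldehyde | O=C[C@@H]1C[C@H]1[C@H](C)COC(c2ccccc2)(c2ccccc2)c2ccccc2
F4 | step 9 | (3Z)-4-[(1S,2R)-2-[(2S)-1-(trityloxy)propan-2-yl]cyclopropyl]but-3-enoic acid | OC(=O)C/C=C\[C@@H]1C[C@H]1[C@H](C)COC(c2ccccc2)(c2ccccc2)c2ccccc2
F5 | step 9 | 4-[(1R,2R)-2-[(2S)-1-(trityloxy)propan-2-yl]cyclopropyl]butanoic acid | OC(=O)CCC[C@@H]1C[C@H]1[C@H](C)COC(c2ccccc2)(c2ccccc2)c2ccccc2
F6 | step 22 | (3S)-3,7-dimethyloct-6-en-1-ol | CC(C)=CCC[C@H](C)CCO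
F7 | step 22 | tert-butyl{[(3S)-3,7-dimethyloct-6-en-1-yl]oxy}dimethylsilane | CC(C)=CCC[C@H](C)CCO[Si](C)(C)C(C)(C)C
F8 | step 22 | (4S)-6-[(tert-butyldimethylsilyl)oxy]-4-methylhexan-1-ol | OCCC[C@H](C)CCO[Si](C)(C)C(C)(C)C
F9 | step 22 | tert-butyl{[(3S)-6-iodo-3-methylhexyl]oxy}dimethylsilane | ICCC[C@H](C)CCO[Si](C)(C)C(C)(C)C
F10 | step 22 | tert-butyldimethyl{[(3S)-3-methyloct-7-yn-1-yl]oxy}silane | C#CCCC[C@H](C)CCO[Si](C)(C)C(C)(C)C
F11 | step 22 | tert-butyl{[(3S,7E)-8-iodo-3,7-dimethyloct-7-en-1-yl]oxy}dimethylsilane | I/C=C(\C)CCC[C@H](C)CCO[Si](C)(C)C(C)(C)C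
F12 | step 22 | methyl 4-[(1R,2R)-2-[(2R,3E,5E,10S)-12-[(tert-butyldimethylsilyl)oxy]-6,10-dimethyldodeca-3,5-dien-2-yl]cyclopropyl]butanoate | COC(=O)CCC[C@@H]1C[C@H]1[C@H](C)/C=C/C=C(\C)CCC[C@H](C)CCO[Si](C)(C)C(C)(C)C
F13 | step 22 | methyl 4-[(1R,2R)-2-[(2R,3E,5E,10S)-12-hydroxy-6,10-dimethyldodeca-3,5-dien-2-yl]cyclopropyl]butanoate | COC(=O)CCC[C@@H]1C[C@H]1[C@H](C)/C=C/C=C(\C)CCC[C@H](C)CCO
F14 | step 22 | methyl 4-[(1R,2R)-2-[(2R,3E,5E,10S)-6,10-dimethyl-12-oxododeca-3,5-dien-2-yl]cyclopropyl]butanoate | COC(=O)CCC[C@@H]1C[C@H]1[C@H](C)/C=C/C=C(\C)CCC[C@H](C)CC=O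
F15 | step 22 | methyl 4-[(1R,2R)-2-[(2R,3E,5E,10S)-13,13-dibromo-6,10-dimethyltrideca-3,5,12-trien-2-yl]cyclopropyl]butanoate | COC(=O)CCC[C@@H]1C[C@H]1[C@H](C)/C=C/C=C(\C)CCC[C@H](C)CC=C(Br)Br
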